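**Retrosynthetic overview**

1. The target is cut into three molecules of (E)-oxyresveratrol 1 (units A, B, C; stilbene numbering: ring 1 = 2,4-dihydroxyphenyl C1–C6, olefin C7/C8, ring 2 = 3,5-dihydroxyphenyl C9–C14). Both rings are closed by phenol oxidation, radical C–C coupling and oxa-Michael addition to a quinone methide.
2. Ring formed first (the 6-hydroxy-dihydrobenzofuran): C8(A)–C5(B) coupling of two 1 gives p-quinone methide 2, and closure O4(B)→C7(A) gives the racemic trans dimer 3.
3. Ring formed last (the 4-hydroxy-6-styryl-dihydrobenzofuran): the remaining ortho-hydroxystilbene of 3 is oxidized, C8(B) couples with C12 of a third 1 to give o-quinone methide 4, and closure O11(C)→C7(B) gives the racemic trimer 5.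
4. The single enantiomer 6 is taken from 5 on a chiral phase; no protecting groups are used.

Assumption: oxyresveratrol (a bulk cosmetic ingredient) counts as a cheap commercial starting material; racemic compounds are listed with the SMILES of the enantiomer that leads to the target.

**Route**

Step 1
Reactants: 1 (E)-oxyresveratrol (two molecules)
Product: 3 (±)-trans δ-type oxyresveratrol dehydrodimer (2R*,3R*), via p-quinone methide 2 (not isolated)
Conditions: AgOAc (0.6 equiv), MeOH, 40 °C, dark, 1 h; stopped at about 50% conversion, 1 recovered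
Reagents that add atoms: none
Why: Ag(I) one-electron oxidation gives the delocalized phenoxyl radical of 1, C8 of one radical bonds to ring-1 C5 (ortho to the 4-OH, less hindered than C3) of a second, and after re-aromatization the 4-OH adds to p-quinone methide 2 in a 5-exo oxa-Michael closure that places the two aryl groups trans (oxidative radical dehydrodimerization, the reaction type that turns resveratrol into δ-viniferin with AgOAc); C2 and C3 are set here as the racemic trans pair.

Step 2
Reactants: 3 (±)-trans δ-type oxyresveratrol dehydrodimer; 1 (E)-oxyresveratrol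
Product: 5 (±)-target (2R*,3R*,2′R*,3′R*), via o-quinone methide 4 (not isolated)
Conditions: 1 (3 equiv), FeCl3·6H2O (2.5 equiv, slow addition), acetone/H2O 2:1, 0 °C → rt, dark; prep. RP-HPLC (C18, MeCN/H2O/HCO2H)
Reagents that add atoms: none
Why: Proposed new method: oxidation of the only conjugated phenol of 3 (O2 of unit B) gives an ortho-quinone-methide-type radical that can bond only through C8 (the ring position para to O2 is quaternary and the ortho position lies between two oxygens); under Fe(III), which with 4-hydroxystilbenes directs C8 to the resorcinol ring of the partner (ε-viniferin-type) and not to its phenol ring (Ag(I), δ-type), C8 is meant to bond to C12 of 1, the ring-2 position flanked only by two small OH groups, giving o-quinone methide 4, which O11 closes by 5-exo oxa-Michael addition to the 2,3-trans dihydrobenzofuran; C3′ is set in the coupling without control by the remote C2/C3 centres (about 1:1) and C2′ trans to it in the closure, so the wanted racemic diastereomer is separated by HPLC from its (2′S*,3′S*) isomer and from δ- and ε-type regioisomers; closest known reaction type: Fe(III)- or peroxidase-mediated oxidative cross-coupling of a stilbene dimer with a stilbene monomer (radical phenol coupling/oxa-Michael cyclization).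

Step 3
Reactants: 5 (±)-target
Product: 6 target (2R,3R,2′R,3′R)
Conditions: prep. HPLC, immobilized amylose tris(3,5-dimethylphenylcarbamate) phase, n-hexane/EtOH/TFA 70:30:0.1, rt
Reagents that add atoms: none
Why: Resolution of a racemate by chromatography on a chiral stationary phase, which separates the enantiomers of dihydrobenzofuran stilbenoids such as δ- and ε-viniferin; no stereocentre is formed, the (2R,3R,2′R,3′R) enantiomer is selected and its identity fixed by ECD and optical rotation against the natural product.

**Compound list**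

1 | (E)-oxyresveratrol, 4-[(E)-2-(3,5-dihydroxyphenyl)ethenyl]benzene-1,3-diol | Oc1ccc(/C=C/c2cc(O)cc(O)c2)c(O)c1 | starting material

2 | p-quinone methide of the C8(A)–C5(B) adduct, 4-[2-(3,5-dihydroxyphenyl)-2-[5-[(E)-2-(3,5-dihydroxyphenyl)ethenyl]-2,4-dihydroxyphenyl]ethylidene]-3-hydroxycyclohexa-2,5-dien-1-one (racemic, not isolated) | Oc1cc(O)cc([C@@H](C=C2C=CC(=O)C=C2O)c2cc(/C=C/c3cc(O)cc(O)c3)c(O)cc2O)c1 | intermediate

3 | (±)-trans δ-type dimer, 4-[(2R*,3R*)-3-(3,5-dihydroxyphenyl)-5-[(E)-2-(3,5-dihydroxyphenyl)ethenyl]-6-hydroxy-2,3-dihydro-1-benzofuran-2-yl]benzene-1,3-diol (racemic) | Oc1cc(O)cc([C@@H]2c3cc(/C=C/c4cc(O)cc(O)c4)c(O)cc3O[C@H]2c2ccc(O)cc2O)c1 | intermediate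

4 | o-quinone methide of the C8(B)–C12(C) adduct: ring 1 of unit B as a 6-ylidenecyclohexa-2,4-dienone still fused to the first dihydrobenzofuran; C8(B) carries the 3,5-dihydroxyphenyl group and the 2,6-dihydroxy-4-[(E)-2-(2,4-dihydroxyphenyl)ethenyl]phenyl group (racemic, not isolated) | Oc1cc(O)cc([C@@H]2C3=CC(=C[C@H](c4cc(O)cc(O)c4)c4c(O)cc(/C=C/c5ccc(O)cc5O)cc4O)C(=O)C=C3O[C@H]2c2ccc(O)cc2O)c1 | intermediate

5 | racemate of 6 | Oc1cc(O)cc([C@@H]2c3cc([C@@H]4Oc5cc(/C=C/c6ccc(O)cc6O)cc(O)c5[C@H]4c4cc(O)cc(O)c4)c(O)cc3O[C@H]2c2ccc(O)cc2O)c1 | intermediate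

6 | 4-[(2R,3R)-5-[(2R,3R)-3-(3,5-dihydroxyphenyl)-6-[(E)-2-(2,4-dihydroxyphenyl)ethenyl]-4-hydroxy-2,3-dihydro-1-benzofuran-2-yl]-3-(3,5-dihydroxyphenyl)-6-hydroxy-2,3-dihydro-1-benzofuran-2-yl]benzene-1,3-diol | Oc1cc(O)cc([C@@H]2c3cc([C@@H]4Oc5cc(/C=C/c6ccc(O)cc6O)cc(O)c5[C@H]4c4cc(O)cc(O)c4)c(O)cc3O[C@H]2c2ccc(O)cc2O)c1 | target

**Totals**

Total step count: 3. Longest linear sequence: 3 (1 → 3 → 5 → 6).

**Steps most likely to fail, with fallbacks**

1. Step 2 (highest risk). The radical of 3 has a single bonding site, but 1 does not. Its ring 1 (C5, the δ-type site) and ring-2 positions C10/C14 (ε-type) compete with C12, 1 also dimerizes with itself, and 3 can cyclize to a 2-arylbenzofuran. The wanted racemic diastereomer is expected in low single-digit yield and must be cut out of an isomer mixture.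
   Fallback (sets out from 3, comes back at 5): give the third unit a silent ring 1.
   - 2,4-Dihydroxybenzaldehyde is silylated (TIPSCl, imidazole, DMF) to 2,4-bis(triisopropylsilyloxy)benzaldehyde F1.
   - 3,5-Dihydroxybenzyl alcohol and Ph3P·HBr (MeCN, reflux) give (3,5-dihydroxybenzyl)triphenylphosphonium bromide F2.
   - Wittig reaction of F2 (LiHMDS 3.1 equiv, THF, −78 °C → rt) with F1, then I2-catalysed Z→E isomerization, gives ring-1-silylated oxyresveratrol F3.
   - Oxidation of 3 (FeCl3·6H2O, acetone/H2O) in the presence of F3 (5 equiv, recovered) gives the ring-1 bis-silyl ether of the racemic trimer F4. Here 3 holds the only conjugated free phenol, and ring 2 of F3 is the best available nucleophile; a bulky carbon electrophile prefers the position between its two hydroxyls, as in the normal alkylation of 5-substituted resorcinols.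
   - TBAF/AcOH (THF, 0 °C) removes both silyl groups and gives 5.

2. Step 1. Unlike resveratrol, oxyresveratrol gives a product that still holds an oxidizable ortho-hydroxystilbene. Coupling can also occur at C3 of ring 1 or on ring 2, and Ag(I) can cyclize 2-hydroxystilbenes to 2-arylbenzofurans. Expected yield is about 35–45% based on recovered 1.
   Fallback (sets out from 1, comes back at 3): make the monomer behave like resveratrol.
   - Peracetylation of 1 (Ac2O, pyridine) gives oxyresveratrol tetraacetate F5.
   - Mild methanolysis (cat. K2CO3, MeOH, −20 °C) removes only the 4-acetate, the one para-conjugated to the olefin, and gives oxyresveratrol 2,3′,5′-triacetate F6.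
   - AgOAc/MeOH couples F6 to the racemic dimer hexaacetate F7. F6 has one free phenol, C3 is shielded by the flanking acetate, and the product has no conjugated free phenol, so it cannot be over-oxidized.
   - K2CO3/MeOH (0 °C) removes the six acetates and gives 3.

3. Step 3. Baseline separation of the enantiomers of a dodecaphenolic trimer at preparative load is not assured.
   Fallback (sets out from 3, comes back at 6): resolve earlier.
   - Racemic 3 is separated on the same type of chiral phase, where δ-viniferin-type dimers resolve well, to give the (2R,3R)-dimer F8.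
   - F8 (2 equiv) is taken through the step 2 coupling with slow addition of 1, so that dimer formed in the flask from 1 stays negligible.
   - The two trimers now formed, 6 and its (2′S,3′S) diastereomer, are separated on achiral C18; the ee of 6 is checked on the analytical chiral column.

**Further compounds**

F1 | step 2 | 2,4-bis(triisopropylsilyloxy)benzaldehyde | CC(C)[Si](Oc1ccc(C=O)c(O[Si](C(C)C)(C(C)C)C(C)C)c1)(C(C)C)C(C)C

F2 | step 2 | (3,5-dihydroxybenzyl)triphenylphosphonium bromide | Oc1cc(O)cc(C[P+](c2ccccc2)(c2ccccc2)c2ccccc2)c1.[Br-]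

F3 | step 2 | (E)-5-[2-[2,4-bis(triisopropylsilyloxy)phenyl]ethenyl]benzene-1,3-diol | CC(C)[Si](Oc1ccc(/C=C/c2cc(O)cc(O)c2)c(O[Si](C(C)C)(C(C)C)C(C)C)c1)(C(C)C)C(C)C

F4 | step 2 | bis(triisopropylsilyl) ether of the (±)-target at O2 and O4 of unit C (racemic) | Oc1cc(O)cc([C@@H]2c3cc([C@@H]4Oc5cc(/C=C/c6ccc(O[Si](C(C)C)(C(C)C)C(C)C)cc6O[Si](C(C)C)(C(C)C)C(C)C)cc(O)c5[C@H]4c4cc(O)cc(O)c4)c(O)cc3O[C@H]2c2ccc(O)cc2O)c1

F5 | step 1 | (E)-oxyresveratrol tetraacetate | CC(=O)Oc1ccc(/C=C/c2cc(OC(C)=O)cc(OC(C)=O)c2)c(OC(C)=O)c1

F6 | step 1 | (E)-oxyresveratrol 2,3′,5′-triacetate (4-OH free) | Oc1ccc(/C=C/c2cc(OC(C)=O)cc(OC(C)=O)c2)c(OC(C)=O)c1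

F7 | step 1 | hexaacetate of the (±)-trans δ-type dimer (4-OH of unit A free, racemic) | CC(=O)Oc1cc(OC(C)=O)cc([C@@H]2c3cc(/C=C/c4cc(OC(C)=O)cc(OC(C)=O)c4)c(OC(C)=O)cc3O[C@H]2c2ccc(O)cc2OC(C)=O)c1

F8 | step 3 | (2R,3R)-enantiomer of the δ-type dimer 3 | Oc1cc(O)cc([C@@H]2c3cc(/C=C/c4cc(O)cc(O)c4)c(O)cc3O[C@H]2c2ccc(O)cc2O)c1
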